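**Strategy.** Ring C is disconnected at C2–C3. Its precursor is a seven-membered cyclic acetal (a 1,3-benzodioxepin-5-one) in which C2, still an acetal carbon, is held between O1 of ring A and the oxygen that will become the C3 hydroxyl. A chiral phosphoric acid opens the C2–O(C3) bond; the free 2'-hydroxyl of ring B turns C2 into the exocyclic carbon of an ortho-quinone methide that keeps O1, and the enediol of the liberated C4 ketol attacks it through C3. One isomerisation thus forges C2–C3, closes ring C, unveils the 3-OH and sets both stereocentres. The fully substituted ring A comes from 2-methoxyresorcinol by C–H borylation, Claisen prenylation and ortho-formylation.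

Key step: step 9

Remark: flavanone numbering (O1, C2, C3, C4, C4a, C5–C8, C8a; ring B primed) is used for all precursors of ring C; TBS = tert-butyldimethylsilyl, prenyl = 3-methylbut-2-en-1-yl.
Assumption: the (R)-configured phosphoric acid is taken to lead to the (2R,3R) series; if the sense of induction proves opposite, its mirror image is used.

Step 1
Reactants: 1 2-methoxyresorcinol
Product: 2 bis-silyl ether 1,3-bis(TBSO)-2-methoxybenzene
Conditions: TBSCl (2.3 equiv), imidazole, DMF, rt
Reagents that add atoms: tert-butyldimethylsilyl chloride, CC(C)(C)[Si](C)(C)Cl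
Why: Imidazole-promoted silyl ether formation on the two equivalent phenols should put fluoride-labile groups on the future O5 and O7 that tolerate every later step.

Step 2
Reactants: 2 bis-silyl ether
Product: 4 free phenol 3,5-bis(TBSO)-4-methoxyphenol, via aryl pinacol boronate 3 (not isolated)
Conditions: [Ir(OMe)(cod)]2 (1.5 mol%), 4,4'-di-tert-butyl-2,2'-bipyridine (3 mol%), B2pin2, hexane, 80 °C; then Oxone (2KHSO5·KHSO4·K2SO4), acetone/H2O, 0 °C to rt
Reagents that add atoms: bis(pinacolato)diboron, CC1(C)OB(OC1(C)C)B1OC(C)(C)C(C)(C)O1 (boron of 3); potassium peroxymonosulfate from Oxone, [K+].[O-]S(=O)(=O)OO (oxygen of 4)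
Why: Sterically controlled iridium-catalysed C–H borylation should take the only C–H that is not ortho to a substituent (para to OMe), and oxidation of the C–B bond then gives the phenol whose oxygen becomes O1, so O1 is differentiated from O5 and O7 from the outset.

Step 3
Reactants: 4 free phenol; 5 tert-butyl 2-methylbut-3-en-2-yl carbonate
Product: 7 prenylphenol 3,5-bis(TBSO)-4-methoxy-2-prenylphenol, via aryl 1,1-dimethylallyl ether 6 (not isolated)
Conditions: Pd(PPh3)4 (2 mol%), THF, 0 °C; then toluene, 110 °C
Reagents that add atoms: none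
Why: Tsuji–Trost O-allylation through the π-(1,1-dimethylallyl)palladium complex should give the tertiary ether 6 under kinetic control, and its aromatic Claisen rearrangement transfers the allyl unit with inversion to an ortho carbon as a linear prenyl group, the para position being blocked by OMe and the two ortho positions being equivalent.

Step 4
Reactants: 7 prenylphenol
Product: 8 salicylaldehyde 4,6-bis(TBSO)-2-hydroxy-5-methoxy-3-prenylbenzaldehyde
Conditions: MgCl2, Et3N, (CH2O)n, MeCN, 80 °C; aq. NH4Cl work-up
Reagents that add atoms: paraformaldehyde (as formaldehyde), C=O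
Why: Magnesium-mediated ortho-formylation should deliver formaldehyde through a six-membered phenoxide chelate to the single free ortho carbon and oxidise the benzylic alkoxide with a second formaldehyde (Oppenauer-type hydride transfer), under conditions too mild to touch the prenyl alkene or the silyl ethers.

Step 5
Reactants: 8 salicylaldehyde
Product: 9 ketol 1-[4,6-bis(TBSO)-2-hydroxy-5-methoxy-3-prenylphenyl]-2-hydroxyethan-1-one
Conditions: 3-ethyl-5-(2-hydroxyethyl)-4-methylthiazolium bromide (10 mol%), i-Pr2NEt (10 mol%), (CH2O)n, THF, 60 °C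
Reagents that add atoms: paraformaldehyde (as formaldehyde), C=O
Why: N-heterocyclic-carbene umpolung (crossed acyloin-type hydroxymethylation) should add the Breslow intermediate of the aldehyde to formaldehyde, the far better acceptor, and release the hydroxymethyl ketone directly at the oxidation level of C4/C3.

Step 6
Reactants: 10 2-(allyloxy)benzaldehyde
Product: 11 dimethyl acetal 1-(allyloxy)-2-(dimethoxymethyl)benzene
Conditions: HC(OMe)3, p-TsOH·H2O (1 mol%), MeOH, rt; K2CO3 quench
Reagents that add atoms: trimethyl orthoformate, COC(OC)OC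
Why: Acid-catalysed acetalisation with the orthoformate as water scavenger should give the exchange partner for step 7.

Step 7
Reactants: 9 ketol; 11 dimethyl acetal
Product: 12 racemic cyclic acetal 2-[2-(allyloxy)phenyl]-6,8-bis(TBSO)-7-methoxy-9-prenyl-4H-1,3-benzodioxepin-5-one
Conditions: pyridinium p-toluenesulfonate (5 mol%), benzene (0.02 M), 5 Å molecular sieves, 45 °C
Reagents that add atoms: none
Why: Transacetalisation with removal of methanol should exchange the primary hydroxyl first and then close the seven-membered ring through O1, held cisoid by the aryl ketone, while the allyl-capped ring B cannot form a quinone methide and the weak acid does not enolise the ketone, so no C–C bond forms at this stage.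

Step 8
Reactants: 12 cyclic acetal
Product: 13 racemic phenol acetal 6,8-bis(TBSO)-2-(2-hydroxyphenyl)-7-methoxy-9-prenyl-4H-1,3-benzodioxepin-5-one
Conditions: Pd(PPh3)4 (3 mol%), N-methylaniline (2 equiv), THF, rt; rapid filtration, used at once
Reagents that add atoms: none
Why: Tsuji–Trost deallylation, in which zerovalent palladium ionises the aryl allyl ether and the weakly basic amine intercepts the π-allyl complex, should free the 2'-hydroxyl under neutral conditions that leave the acetal, the silyl ethers and the prenyl group (no allylic leaving group) intact.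

Step 9
Reactants: 13 phenol acetal
Product: 15 (2R,3R)-5,7-bis(TBSO)-3-hydroxy-2-(2-hydroxyphenyl)-6-methoxy-8-prenylchroman-4-one, via aryloxy ortho-quinone methide 14 (not isolated)
Conditions: (R)-TRIP [(R)-3,3'-bis(2,4,6-triisopropylphenyl)-1,1'-binaphthyl-2,2'-diyl hydrogen phosphate] (10 mol%), toluene (0.01 M), 4 Å molecular sieves, −20 °C to rt
Reagents that add atoms: none
Why: Proposed new method: the phosphoric acid should protonate the alkyl acetal oxygen (the one on C3) while its P=O accepts the 2'-OH proton, so that the C2–O(C3) bond breaks to the neutral, O1-substituted ortho-quinone methide 14 with a free C3–OH ketol; acid-catalysed enolisation to the C3=C4 enediol and conjugate addition of C3 to the methide carbon C2 rearomatise ring B and form the C2–C3 bond, the closest known reaction types being phosphoric-acid-catalysed enol additions to ortho-quinone methides generated from ortho-hydroxybenzyl alcohols and the acid-mediated O-to-C (Petasis–Ferrier-type) rearrangement of cyclic enol acetals. Ring C closes in a 6-(enolendo)-exo-trig mode (C3=C4 inside the new ring, C2=C1' exocyclic). C2 is set by the catalyst, which holds the methide carbonyl oxygen and the enediol OH in one hydrogen-bonded assembly and exposes one face of C2; C3 follows from a chair-like transition state with the ring-B residue and the C3–OH pseudo-equatorial, and 2,3-trans is also the thermodynamic outcome because C3 can equilibrate through the enediol. The step needs C3 rather than C4 attack of the enediol and C- rather than O-attack: reclosure through any oxygen only regenerates acetals that ionise again, loss of O1 instead of O(C3) gives a quinone methide from which C3 could reach C2 only through a three-membered ring and so merely recloses, and attack through C3 is favoured because it develops the aryl- and oxygen-stabilised C4 oxocarbenium and creates the less hindered secondary centre. Low temperature and high dilution should suppress the uncatalysed background and intermolecular addition.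

Step 10
Reactants: 15 bis-silyl ether of floranol
Product: 16 floranol
Conditions: HF·pyridine, pyridine, THF, 0 °C to rt
Reagents that add atoms: none
Why: Fluoride should cleave both aryl silyl ethers (strong Si–F bond) in a pyridine-buffered medium that is neither basic enough to open ring C or enolise C3 nor acidic enough to cyclise the 7-OH onto the prenyl group, so the stereocentres from step 9 are untouched.

**Compound list**

1 | 2-methoxyresorcinol (2-methoxybenzene-1,3-diol) | COc1c(O)cccc1O | starting material
2 | 1,3-bis(tert-butyldimethylsilyloxy)-2-methoxybenzene | COc1c(O[Si](C)(C)C(C)(C)C)cccc1O[Si](C)(C)C(C)(C)C | intermediate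
3 | 2-[3,5-bis(tert-butyldimethylsilyloxy)-4-methoxyphenyl]-4,4,5,5-tetramethyl-1,3,2-dioxaborolane | COc1c(O[Si](C)(C)C(C)(C)C)cc(B2OC(C)(C)C(C)(C)O2)cc1O[Si](C)(C)C(C)(C)C | intermediate (not isolated)
4 | 3,5-bis(tert-butyldimethylsilyloxy)-4-methoxyphenol | COc1c(O[Si](C)(C)C(C)(C)C)cc(O)cc1O[Si](C)(C)C(C)(C)C | intermediate
5 | tert-butyl 2-methylbut-3-en-2-yl carbonate | C=CC(C)(C)OC(=O)OC(C)(C)C | starting material
6 | 1,3-bis(tert-butyldimethylsilyloxy)-2-methoxy-5-[(2-methylbut-3-en-2-yl)oxy]benzene | COc1c(O[Si](C)(C)C(C)(C)C)cc(OC(C)(C)C=C)cc1O[Si](C)(C)C(C)(C)C | intermediate (not isolated)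
7 | 3,5-bis(tert-butyldimethylsilyloxy)-4-methoxy-2-(3-methylbut-2-en-1-yl)phenol | COc1c(O[Si](C)(C)C(C)(C)C)cc(O)c(CC=C(C)C)c1O[Si](C)(C)C(C)(C)C | intermediate
8 | 4,6-bis(tert-butyldimethylsilyloxy)-2-hydroxy-5-methoxy-3-(3-methylbut-2-en-1-yl)benzaldehyde | COc1c(O[Si](C)(C)C(C)(C)C)c(C=O)c(O)c(CC=C(C)C)c1O[Si](C)(C)C(C)(C)C | intermediate
9 | 1-[4,6-bis(tert-butyldimethylsilyloxy)-2-hydroxy-5-methoxy-3-(3-methylbut-2-en-1-yl)phenyl]-2-hydroxyethan-1-one | COc1c(O[Si](C)(C)C(C)(C)C)c(C(=O)CO)c(O)c(CC=C(C)C)c1O[Si](C)(C)C(C)(C)C | intermediate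
10 | 2-(allyloxy)benzaldehyde | C=CCOc1ccccc1C=O | starting material
11 | 1-(allyloxy)-2-(dimethoxymethyl)benzene | C=CCOc1ccccc1C(OC)OC | intermediate
12 | racemic 2-[2-(allyloxy)phenyl]-6,8-bis(tert-butyldimethylsilyloxy)-7-methoxy-9-(3-methylbut-2-en-1-yl)-4H-1,3-benzodioxepin-5-one | COc1c(O[Si](C)(C)C(C)(C)C)c2C(=O)COC(c3ccccc3OCC=C)Oc2c(CC=C(C)C)c1O[Si](C)(C)C(C)(C)C | intermediate
13 | racemic 6,8-bis(tert-butyldimethylsilyloxy)-2-(2-hydroxyphenyl)-7-methoxy-9-(3-methylbut-2-en-1-yl)-4H-1,3-benzodioxepin-5-one | COc1c(O[Si](C)(C)C(C)(C)C)c2C(=O)COC(c3ccccc3O)Oc2c(CC=C(C)C)c1O[Si](C)(C)C(C)(C)C | intermediate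
14 | 1-[4,6-bis(tert-butyldimethylsilyloxy)-5-methoxy-3-(3-methylbut-2-en-1-yl)-2-[(6-oxocyclohexa-2,4-dien-1-ylidene)methoxy]phenyl]-2-hydroxyethan-1-one | COc1c(O[Si](C)(C)C(C)(C)C)c(C(=O)CO)c(OC=C2C=CC=CC2=O)c(CC=C(C)C)c1O[Si](C)(C)C(C)(C)C | intermediate (not isolated)
15 | (2R,3R)-5,7-bis(tert-butyldimethylsilyloxy)-3-hydroxy-2-(2-hydroxyphenyl)-6-methoxy-8-(3-methylbut-2-en-1-yl)-2,3-dihydro-4H-chromen-4-one | COc1c(O[Si](C)(C)C(C)(C)C)c(CC=C(C)C)c2c(c1O[Si](C)(C)C(C)(C)C)C(=O)[C@H](O)[C@@H](c1ccccc1O)O2 | intermediate
16 | floranol, (2R,3R)-3,5,7-trihydroxy-2-(2-hydroxyphenyl)-6-methoxy-8-(3-methylbut-2-en-1-yl)-2,3-dihydro-4H-chromen-4-one | COc1c(O)c(CC=C(C)C)c2c(c1O)C(=O)[C@H](O)[C@@H](c1ccccc1O)O2 | target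

**Step count.** Total steps: 10. Longest linear sequence: 9 steps (1 → 2 → 4 → 7 → 8 → 9 → 12 → 13 → 15 → 16).

**Steps most likely to fail**

1. Step 9 (the proposed new method). The enediol may close through C4 instead of C3, giving a five-membered benzofuranol aldehyde. The acetal may also rearrange without the catalyst, which would cost facial control. Ring C may reopen at O1–C2 through the ring-B quinone methide and erode the enantiomeric purity. The fallback uses known chemistry and the same C2–C3 ring closure, but is racemic and needs a resolution. It sets out from 9, with ring B taken from 10, and comes back at 15.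
   - Aldehyde 10 is reduced (NaBH4, MeOH) to [2-(allyloxy)phenyl]methanol F1 and brominated (CBr4, PPh3, CH2Cl2, 0 °C) to 1-(allyloxy)-2-(bromomethyl)benzene F2.
   - The O1 phenol of 9 is alkylated with F2 (K2CO3, acetone, rt) to the benzyl ether ketol F3.
   - Dess–Martin periodinane (CH2Cl2, rt) oxidises the primary ketol to the aryl glyoxal F4.
   - Irradiation of F4 (blue LEDs, 440 nm, degassed benzene) should trigger a Norrish–Yang photocyclisation, a known reaction type of ortho-alkoxyaryl 1,2-dicarbonyl compounds. The excited dicarbonyl abstracts a benzylic O1–CH2 hydrogen through the aldehyde oxygen, and the 1,6-biradical recombines between C2 and C3. This closes ring C with the C3–OH and the C4 ketone in place; the 5-O-silyl group offers no abstractable hydrogen.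
   - Catalytic Et3N equilibrates C3 to the racemic 2,3-trans allyl ether F5.
   - Preparative HPLC on a chiral stationary phase gives the (2R,3R) allyl ether F6, and deallylation as in step 8 returns 15.

2. Step 7. The exchange may stop at open-chain or oligomeric acetals, because the hydrogen-bonded O1–H, flanked by the acyl and prenyl groups, is a poor nucleophile. The acid may also isomerise the ketol towards the hydroxy aldehyde. The fallback sets out from 9 and 11 and comes back at 12; it attaches O1 first, irreversibly, under base.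
   - Acetal 11 is converted with acetyl chloride (neat, 0 °C to rt) into 1-(allyloxy)-2-[chloro(methoxy)methyl]benzene F7.
   - The sodium phenoxide of 9 (NaH, 1.0 equiv, THF, 0 °C; only the phenol is deprotonated) is alkylated with F7 to the open-chain O1 mixed acetal F8.
   - The ring is then closed by the better nucleophile, the primary hydroxyl, through intramolecular exchange of the methoxy group (pyridinium p-toluenesulfonate, 5 Å molecular sieves, high dilution), giving 12.

3. Step 5. The hindered, hydrogen-bonded aldehyde may fail to enter the carbene cycle while formaldehyde condenses with itself, or the product may be hydroxymethylated a second time. The fallback sets out from 8 and comes back at 9; it replaces umpolung of the aldehyde by a hydroxymethyl anion equivalent.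
   - [(Methoxymethoxy)methyl]lithium (from Bu3SnCH2OCH2OCH3 and n-BuLi, THF, −78 °C, 2.2 equiv, the first consumed by the phenol) adds to 8 to give the mono-protected diol F9.
   - MnO2 (CH2Cl2, rt) oxidises the benzylic alcohol to the protected ketol F10.
   - Me2BBr (CH2Cl2, −78 °C) followed by aq. NaHCO3 removes the methoxymethyl group and returns 9.

**Further compounds**

F1 | step 9 | [2-(allyloxy)phenyl]methanol | C=CCOc1ccccc1CO
F2 | step 9 | 1-(allyloxy)-2-(bromomethyl)benzene | C=CCOc1ccccc1CBr
F3 | step 9 | 1-[2-[[2-(allyloxy)phenyl]methoxy]-4,6-bis(tert-butyldimethylsilyloxy)-5-methoxy-3-(3-methylbut-2-en-1-yl)phenyl]-2-hydroxyethan-1-one | COc1c(O[Si](C)(C)C(C)(C)C)c(C(=O)CO)c(OCc2ccccc2OCC=C)c(CC=C(C)C)c1O[Si](C)(C)C(C)(C)C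
F4 | step 9 | 2-[2-[[2-(allyloxy)phenyl]methoxy]-4,6-bis(tert-butyldimethylsilyloxy)-5-methoxy-3-(3-methylbut-2-en-1-yl)phenyl]-2-oxoacetaldehyde | COc1c(O[Si](C)(C)C(C)(C)C)c(C(=O)C=O)c(OCc2ccccc2OCC=C)c(CC=C(C)C)c1O[Si](C)(C)C(C)(C)C
F5 | step 9 | racemic 2,3-trans-2-[2-(allyloxy)phenyl]-5,7-bis(tert-butyldimethylsilyloxy)-3-hydroxy-6-methoxy-8-(3-methylbut-2-en-1-yl)-2,3-dihydro-4H-chromen-4-one (both enantiomers) | COc1c(O[Si](C)(C)C(C)(C)C)c(CC=C(C)C)c2c(c1O[Si](C)(C)C(C)(C)C)C(=O)[C@H](O)[C@@H](c1ccccc1OCC=C)O2.COc1c(O[Si](C)(C)C(C)(C)C)c(CC=C(C)C)c2c(c1O[Si](C)(C)C(C)(C)C)C(=O)[C@@H](O)[C@H](c1ccccc1OCC=C)O2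
F6 | step 9 | (2R,3R)-2-[2-(allyloxy)phenyl]-5,7-bis(tert-butyldimethylsilyloxy)-3-hydroxy-6-methoxy-8-(3-methylbut-2-en-1-yl)-2,3-dihydro-4H-chromen-4-one | COc1c(O[Si](C)(C)C(C)(C)C)c(CC=C(C)C)c2c(c1O[Si](C)(C)C(C)(C)C)C(=O)[C@H](O)[C@@H](c1ccccc1OCC=C)O2
F7 | step 7 | 1-(allyloxy)-2-[chloro(methoxy)methyl]benzene | C=CCOc1ccccc1C(Cl)OC
F8 | step 7 | racemic 1-[2-[[2-(allyloxy)phenyl](methoxy)methoxy]-4,6-bis(tert-butyldimethylsilyloxy)-5-methoxy-3-(3-methylbut-2-en-1-yl)phenyl]-2-hydroxyethan-1-one | COc1c(O[Si](C)(C)C(C)(C)C)c(C(=O)CO)c(OC(OC)c2ccccc2OCC=C)c(CC=C(C)C)c1O[Si](C)(C)C(C)(C)C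
F9 | step 5 | racemic 1-[4,6-bis(tert-butyldimethylsilyloxy)-2-hydroxy-5-methoxy-3-(3-methylbut-2-en-1-yl)phenyl]-2-(methoxymethoxy)ethan-1-ol | COc1c(O[Si](C)(C)C(C)(C)C)c(C(O)COCOC)c(O)c(CC=C(C)C)c1O[Si](C)(C)C(C)(C)C
F10 | step 5 | 1-[4,6-bis(tert-butyldimethylsilyloxy)-2-hydroxy-5-methoxy-3-(3-methylbut-2-en-1-yl)phenyl]-2-(methoxymethoxy)ethan-1-one | COc1c(O[Si](C)(C)C(C)(C)C)c(C(=O)COCOC)c(O)c(CC=C(C)C)c1O[Si](C)(C)C(C)(C)C
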